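**Plan**
1. Retrosynthetic cuts: first the pyranone C3–CH2 bond (sp2–sp3 Negishi coupling, last step), then the cyclohexene C1–CH2 bond (enol triflate coupling), then the two ring bonds C1–C6 and C4–C5 of the cyclohexene (ring numbered C1 chain-bearing, C2 methyl-bearing, C6 gem-dimethyl).
2. Enabling feature: alkene carbon C1 lies between quaternary C6 and methyl-bearing C2. At the ketone level (2,2,6-trimethylcyclohexanone), C1 is an acyl carbon, C6/C5 are the α- and carbonyl carbons of isobutyraldehyde, and C1–C2(Me)–C3–C4 is a tigloyl unit. A formal [4+2] of methylvinylketene with the isobutyraldehyde enamine makes C1–C6 (the most hindered bond) and C4–C5 in one operation.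
3. Forward, carbocyclic half: ring (steps 1–4), homopropargyl unit (5–6), then carboalumination/ethylene oxide for the E-trisubstituted alkene and iodination (7–8).
4. Forward, bis-lactone half from furan-3-carbaldehyde: the furan becomes the butyrolactone (photooxygenation, reductions), the dihydropyranone closes by metathesis, then α-bromination (9–14); the halves are joined in step 15.
5. Stereochemistry: pyranone C6 (R) from Keck allylation; butyrolactone C4 (R) from ligand-controlled copper hydride conjugate reduction; E-alkene from syn-carboalumination.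

Key step: step 2

Assumption: in step 11 the (S)-antipode of the bisphosphine is taken as the one that delivers hydride to the face giving the (R)-lactone carbon; the sense should be confirmed on the first run and the (R)-ligand used if it is opposite.

**Step 1**
Reactants: 1 isobutyraldehyde; 2 pyrrolidine
Product: 3 1-(2-methylprop-1-en-1-yl)pyrrolidine
Conditions: K2CO3, Et2O, 0 °C to rt; distillation
Reagents that add atoms: none
Why: Stork enamine condensation; the aldehyde has a single α-hydrogen, so only one enamine can form.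

**Step 2**
Reactants: 3 1-(2-methylprop-1-en-1-yl)pyrrolidine; 4 tigloyl chloride
Product: 7 2,6,6-trimethylcyclohexa-2,4-dien-1-one, via methylvinylketene 5 (not isolated), via aminoenone 6 (not isolated)
Conditions: Et3N (1.5 equiv), CHCl3, slow addition of 4 at 0 °C, then 60 °C; then AcOH, NaOAc, aq. THF, 60 °C
Reagents that add atoms: none
Why: Proposed new method: Et3N should dehydrochlorinate 4 through its γ-methyl group to methylvinylketene 5, whose carbonyl carbon is attacked by the nucleophilic β-carbon of enamine 3 to forge the C1–C6 bond (the quaternary centre) and give an iminium dienolate zwitterion; the γ-terminus of the dienolate then closes on the iminium carbon (C4–C5 bond, intramolecular vinylogous Mannich reaction) to aminoenone 6, which should lose pyrrolidine by vinylogous E1cB elimination on warming with acetic acid to give 7. The closest known reaction types are the [2+2] cycloaddition of ketenes with aldehyde enamines and the annulation of enamines with α,β-unsaturated acid chlorides; the cyclohexenone is not an established outcome for this pair, hence the label. The six-membered ring closes in a 6-(enolendo)-exo-trig mode. The amino-bearing stereocentre of 6 is racemic and disappears on elimination, so no stereocontrol is needed. The step needs C-attack at the ketene carbonyl and six- over four-ring closure: the polarity of both partners fixes the first, and the fully substituted α-carbon of the dienolate, the reversibility of the zwitterion and heating should funnel any cyclobutanone to the more stable six-membered ring.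

**Step 3**
Reactants: 7 2,6,6-trimethylcyclohexa-2,4-dien-1-one
Product: 8 2,2,6-trimethylcyclohexan-1-one (racemic)
Conditions: H2 (1 atm), Pd/C, EtOAc, rt
Reagents that add atoms: none
Why: Heterogeneous catalytic hydrogenation should saturate both C=C bonds and leave the hindered ketone; the methyl-bearing stereocentre is racemic and is erased in step 4.

**Step 4**
Reactants: 8 2,2,6-trimethylcyclohexan-1-one
Product: 9 2,6,6-trimethylcyclohex-1-en-1-yl trifluoromethanesulfonate
Conditions: LiN(i-Pr)2 (LDA), THF, −78 °C; then PhNTf2, −78 °C to rt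
Reagents that add atoms: N-phenylbis(trifluoromethanesulfonimide), O=S(=O)(N(c1ccccc1)S(=O)(=O)C(F)(F)F)C(F)(F)F
Why: Enol triflate formation; the only α-hydrogen sits on the methyl-bearing carbon, so a single enolate forms and O-sulfonylation fixes the tetrasubstituted alkene position.

**Step 5**
Reactants: 10 (4-bromobut-1-yn-1-yl)trimethylsilane; 9 2,6,6-trimethylcyclohex-1-en-1-yl trifluoromethanesulfonate
Product: 12 trimethyl[4-(2,6,6-trimethylcyclohex-1-en-1-yl)but-1-yn-1-yl]silane, via homopropargylzinc bromide 11 (not isolated)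
Conditions: 10, Zn dust, LiCl, THF, 50 °C; then 9, Pd(OAc)2 (5 mol%), SPhos (10 mol%), THF/NMP, 60 °C
Reagents that add atoms: none
Why: Negishi coupling; zerovalent palladium inserts into the vinyl triflate, the primary homopropargylzinc (no β-leaving group, alkyne capped by silicon) transmetalates, and the bulky biarylphosphine should promote reductive elimination at the hindered carbon.

**Step 6**
Reactants: 12 trimethyl[4-(2,6,6-trimethylcyclohex-1-en-1-yl)but-1-yn-1-yl]silane
Product: 13 2-(but-3-yn-1-yl)-1,3,3-trimethylcyclohex-1-ene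
Conditions: K2CO3, MeOH, rt
Reagents that add atoms: none
Why: Methanolysis of the alkynyl C–Si bond (protodesilylation) is selective and frees the terminal alkyne.

**Step 7**
Reactants: 13 2-(but-3-yn-1-yl)-1,3,3-trimethylcyclohex-1-ene
Product: 16 (E)-4-methyl-6-(2,6,6-trimethylcyclohex-1-en-1-yl)hex-3-en-1-ol, via alkenylalane 14 (not isolated), via lithium alkenylaluminate 15 (not isolated)
Conditions: Me3Al (2 equiv), Cp2ZrCl2 (0.25 equiv), CH2Cl2, 0 °C to rt; then n-BuLi, THF/hexane, −78 °C; then ethylene oxide, −78 °C to rt; aq. potassium sodium tartrate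
Reagents that add atoms: trimethylaluminium, C[Al](C)C; ethylene oxide, C1CO1
Why: Zirconium-catalysed Negishi carboalumination adds methyl and aluminium syn across the terminal alkyne (aluminium at the terminus), and the aluminate opens ethylene oxide with retention at the alkenyl carbon, so the E-trisubstituted alkene is set.

**Step 8**
Reactants: 16 (E)-4-methyl-6-(2,6,6-trimethylcyclohex-1-en-1-yl)hex-3-en-1-ol
Product: 17 (E)-2-(6-iodo-3-methylhex-3-en-1-yl)-1,3,3-trimethylcyclohex-1-ene
Conditions: PPh3, imidazole, I2, CH2Cl2, 0 °C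
Reagents that add atoms: iodine, II
Why: Appel-type iodination by SN2 at the primary carbinol carbon should leave both alkenes and the E geometry untouched.

**Step 9**
Reactants: 18 furan-3-carbaldehyde
Product: 19 (R)-1-(furan-3-yl)but-3-en-1-ol
Conditions: (R)-BINOL (10 mol%), Ti(OiPr)4 (10 mol%), 4 Å molecular sieves, allyltributylstannane, CH2Cl2, −20 °C
Reagents that add atoms: allyltributylstannane, C=CC[Sn](CCCC)(CCCC)CCCC
Why: Keck asymmetric allylation; the (R)-BINOL–titanium Lewis acid should direct allyl transfer to the aldehyde face that gives the (R)-carbinol, as for aryl aldehydes.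

**Step 10**
Reactants: 19 (R)-1-(furan-3-yl)but-3-en-1-ol
Product: 21 4-[(1R)-1-hydroxybut-3-en-1-yl]furan-2(5H)-one, via hydroxybutenolide 20 (not isolated)
Conditions: O2, hν, rose bengal (cat.), i-Pr2NEt, CH2Cl2/MeOH, −78 °C; then NaBH4, 0 °C; then aq. HCl to pH 3
Reagents that add atoms: oxygen, O=O
Why: Singlet oxygen [4+2] addition to the furan followed by Kornblum–DeLaMare-type fragmentation, in which the hindered amine removes the less hindered ring proton, should give the 4-substituted 5-hydroxybutenolide; borohydride reduces its masked aldehyde and the hydroxy acid relactonizes, with the carbinol centre untouched.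

**Step 11**
Reactants: 21 4-[(1R)-1-hydroxybut-3-en-1-yl]furan-2(5H)-one
Product: 22 (4R)-4-[(1R)-1-hydroxybut-3-en-1-yl]dihydrofuran-2(3H)-one
Conditions: Cu(OAc)2·H2O (3 mol%), (S)-DTBM-SEGPHOS (3 mol%), (EtO)2MeSiH, t-BuOH, toluene, 0 °C; then NH4F, MeOH
Reagents that add atoms: none
Why: Ligand-controlled copper hydride 1,4-reduction (Stryker-type) of the β-substituted butenolide; the chiral bisphosphine should set the (R)-lactone carbon by face-selective hydride delivery to the β-carbon, and the isolated terminal alkene should not react at 0 °C.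

**Step 12**
Reactants: 22 (4R)-4-[(1R)-1-hydroxybut-3-en-1-yl]dihydrofuran-2(3H)-one
Product: 23 (1R)-1-[(3R)-5-oxotetrahydrofuran-3-yl]but-3-en-1-yl acrylate
Conditions: acryloyl chloride, i-Pr2NEt, CH2Cl2, −78 to −20 °C
Reagents that add atoms: acryloyl chloride, C=CC(Cl)=O
Why: O-acylation of the secondary alcohol with an acid chloride; low temperature and a non-nucleophilic base should keep the hydroxy lactone from acyl migration.

**Step 13**
Reactants: 23 (1R)-1-[(3R)-5-oxotetrahydrofuran-3-yl]but-3-en-1-yl acrylate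
Product: 24 (6R)-6-[(3R)-5-oxotetrahydrofuran-3-yl]-5,6-dihydro-2H-pyran-2-one
Conditions: second-generation Grubbs catalyst (5 mol%), CH2Cl2 (0.01 M), 40 °C
Reagents that add atoms: none
Why: Ring-closing metathesis of the acrylate with the terminal alkene closes the six-membered unsaturated lactone and releases ethene; no stereocentre is touched.

**Step 14**
Reactants: 24 (6R)-6-[(3R)-5-oxotetrahydrofuran-3-yl]-5,6-dihydro-2H-pyran-2-one
Product: 26 (6R)-3-bromo-6-[(3R)-5-oxotetrahydrofuran-3-yl]-5,6-dihydro-2H-pyran-2-one, via dibromolactone 25 (not isolated)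
Conditions: Br2, CH2Cl2, 0 °C to rt; then Et3N, 0 °C
Reagents that add atoms: bromine, BrBr
Why: Bromine addition to the enoate followed by dehydrobromination; the α-hydrogen is the most acidic, so HBr is lost to give the α-bromo enoate.

**Step 15**
Reactants: 17 (E)-2-(6-iodo-3-methylhex-3-en-1-yl)-1,3,3-trimethylcyclohex-1-ene; 26 (6R)-3-bromo-6-[(3R)-5-oxotetrahydrofuran-3-yl]-5,6-dihydro-2H-pyran-2-one
Product: 28 (6R)-3-[(3E)-4-methyl-6-(2,6,6-trimethylcyclohex-1-en-1-yl)hex-3-en-1-yl]-6-[(3R)-5-oxotetrahydrofuran-3-yl]-5,6-dihydro-2H-pyran-2-one (CNP0207009.2), via homoallylzinc iodide 27 (not isolated)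
Conditions: 17, Zn dust, LiCl, THF, 40 °C; then 26, Pd(OAc)2 (5 mol%), SPhos (10 mol%), THF, rt
Reagents that add atoms: none
Why: Negishi coupling; the neutral alkylzinc should tolerate both lactones, oxidative addition of zerovalent palladium to the α-bromo enoate is fast, and neither stereocentre nor the E-alkene takes part.

**Compound list**
1 | isobutyraldehyde (2-methylpropanal) | CC(C)C=O | starting material
2 | pyrrolidine | C1CCNC1 | starting material
3 | 1-(2-methylprop-1-en-1-yl)pyrrolidine | CC(C)=CN1CCCC1 | intermediate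
4 | tigloyl chloride, (E)-2-methylbut-2-enoyl chloride | C/C=C(\C)C(Cl)=O | starting material
5 | methylvinylketene (2-methylbuta-1,3-dien-1-one) | C=CC(C)=C=O | intermediate (not isolated)
6 | 2,6,6-trimethyl-5-(pyrrolidin-1-yl)cyclohex-2-en-1-one (racemic) | CC1=CCC(N2CCCC2)C(C)(C)C1=O | intermediate (not isolated)
7 | 2,6,6-trimethylcyclohexa-2,4-dien-1-one | CC1=CC=CC(C)(C)C1=O | intermediate
8 | 2,2,6-trimethylcyclohexan-1-one (racemic) | CC1CCCC(C)(C)C1=O | intermediate
9 | 2,6,6-trimethylcyclohex-1-en-1-yl trifluoromethanesulfonate | CC1=C(OS(=O)(=O)C(F)(F)F)C(C)(C)CCC1 | intermediate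
10 | (4-bromobut-1-yn-1-yl)trimethylsilane | C[Si](C)(C)C#CCCBr | starting material
11 | [4-(trimethylsilyl)but-3-yn-1-yl]zinc bromide | C[Si](C)(C)C#CCC[Zn]Br | intermediate (not isolated)
12 | trimethyl[4-(2,6,6-trimethylcyclohex-1-en-1-yl)but-1-yn-1-yl]silane | CC1=C(CCC#C[Si](C)(C)C)C(C)(C)CCC1 | intermediate
13 | 2-(but-3-yn-1-yl)-1,3,3-trimethylcyclohex-1-ene | CC1=C(CCC#C)C(C)(C)CCC1 | intermediate
14 | dimethyl[(E)-2-methyl-4-(2,6,6-trimethylcyclohex-1-en-1-yl)but-1-en-1-yl]alane | CC1=C(CC/C(C)=C/[Al](C)C)C(C)(C)CCC1 | intermediate (not isolated)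
15 | lithium butyl(dimethyl)[(E)-2-methyl-4-(2,6,6-trimethylcyclohex-1-en-1-yl)but-1-en-1-yl]aluminate | [Li+].CCCC[Al-](C)(C)/C=C(\C)CCC1=C(C)CCCC1(C)C | intermediate (not isolated)
16 | (E)-4-methyl-6-(2,6,6-trimethylcyclohex-1-en-1-yl)hex-3-en-1-ol | CC1=C(CC/C(C)=C/CCO)C(C)(C)CCC1 | intermediate
17 | (E)-2-(6-iodo-3-methylhex-3-en-1-yl)-1,3,3-trimethylcyclohex-1-ene | CC1=C(CC/C(C)=C/CCI)C(C)(C)CCC1 | intermediate
18 | furan-3-carbaldehyde | O=Cc1ccoc1 | starting material
19 | (R)-1-(furan-3-yl)but-3-en-1-ol | O[C@H](CC=C)c1ccoc1 | intermediate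
20 | 5-hydroxy-4-[(1R)-1-hydroxybut-3-en-1-yl]furan-2(5H)-one (hemiacetal epimers) | O[C@H](CC=C)C1=CC(=O)OC1O | intermediate (not isolated)
21 | 4-[(1R)-1-hydroxybut-3-en-1-yl]furan-2(5H)-one | O[C@H](CC=C)C1=CC(=O)OC1 | intermediate
22 | (4R)-4-[(1R)-1-hydroxybut-3-en-1-yl]dihydrofuran-2(3H)-one | O[C@H](CC=C)[C@H]1COC(=O)C1 | intermediate
23 | (1R)-1-[(3R)-5-oxotetrahydrofuran-3-yl]but-3-en-1-yl acrylate | C=CC(=O)O[C@H](CC=C)[C@H]1COC(=O)C1 | intermediate
24 | (6R)-6-[(3R)-5-oxotetrahydrofuran-3-yl]-5,6-dihydro-2H-pyran-2-one | O=C1C=CC[C@H]([C@H]2COC(=O)C2)O1 | intermediate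
25 | (6R)-3,4-dibromo-6-[(3R)-5-oxotetrahydrofuran-3-yl]tetrahydro-2H-pyran-2-one (C3/C4 isomers) | BrC1C(Br)C[C@H]([C@H]2COC(=O)C2)OC1=O | intermediate (not isolated)
26 | (6R)-3-bromo-6-[(3R)-5-oxotetrahydrofuran-3-yl]-5,6-dihydro-2H-pyran-2-one | BrC1=CC[C@H]([C@H]2COC(=O)C2)OC1=O | intermediate
27 | [(E)-4-methyl-6-(2,6,6-trimethylcyclohex-1-en-1-yl)hex-3-en-1-yl]zinc iodide | CC1=C(CC/C(C)=C/CC[Zn]I)C(C)(C)CCC1 | intermediate (not isolated)
28 | (6R)-3-[(3E)-4-methyl-6-(2,6,6-trimethylcyclohex-1-en-1-yl)hex-3-en-1-yl]-6-[(3R)-5-oxotetrahydrofuran-3-yl]-5,6-dihydro-2H-pyran-2-one | CC1=C(CC/C(C)=C/CCC2=CC[C@H]([C@H]3COC(=O)C3)OC2=O)C(C)(C)CCC1 | target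

**Step count and risks**
Total steps: 15. Longest linear sequence: 9 steps (steps 1–8, then 15); the bis-lactone branch is 6 steps (9–14) before the union.

Steps most likely to fail:

1. Step 2 (proposed new method). Ketene dimerisation, four-ring instead of six-ring closure, or incomplete loss of the amine may prevail. Fallback, setting out from 3 and coming back at 8: enamine 3 is used in a Stork-type Robinson annulation with pent-1-en-3-one (then aqueous acid) to give 2,4,4-trimethylcyclohex-2-en-1-one F1. Nucleophilic epoxidation (H2O2, NaOH, MeOH) gives 1,5,5-trimethyl-7-oxabicyclo[4.1.0]heptan-2-one F2. Wharton transposition (N2H4·H2O, AcOH, MeOH) moves the oxygen next to the quaternary carbon and gives 2,6,6-trimethylcyclohex-2-en-1-ol F3. Oxidation with MnO2 gives 2,6,6-trimethylcyclohex-2-en-1-one F4, and hydrogenation (H2, Pd/C) gives 8.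

2. Step 11. Facial selectivity may be poor if the ligand and the adjacent carbinol centre are mismatched; the terminal alkene may be reduced, or the acyl group of the hydroxy lactone may migrate. Fallback, setting out from 18 and coming back at 22, in which the lactone centre is set first on a substrate without other alkenes or stereocentres: 18 is converted (HC(OMe)3, MeOH, cat. TsOH) to 3-(dimethoxymethyl)furan F5. Photooxygenation and borohydride reduction as in step 10 give 4-(dimethoxymethyl)furan-2(5H)-one F6. Asymmetric hydrogenation (H2, Ru(OAc)2(BINAP), antipode chosen for the R product) gives (R)-4-(dimethoxymethyl)dihydrofuran-2(3H)-one F7. Mild acid hydrolysis gives (R)-5-oxotetrahydrofuran-3-carbaldehyde F8, which is used at once in a Keck allylation with (R)-BINOL under reagent control to give 22.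

3. Step 15. Slow transmetalation with β-hydride elimination and loss of bromine from 26, or ring-opening of a lactone, may erode the union. Fallback, setting out from 17 and 22 and coming back at 28, in which the pyranone is closed last by metathesis: sodium triethyl phosphonoacetate (NaH, THF/DMF) is alkylated with 17 to give ethyl (E)-2-(diethoxyphosphoryl)-6-methyl-8-(2,6,6-trimethylcyclohex-1-en-1-yl)oct-5-enoate F9. Horner–Wadsworth–Emmons reaction with aqueous formaldehyde (K2CO3) gives ethyl (E)-6-methyl-2-methylene-8-(2,6,6-trimethylcyclohex-1-en-1-yl)oct-5-enoate F10. Saponification (LiOH) gives (E)-6-methyl-2-methylene-8-(2,6,6-trimethylcyclohex-1-en-1-yl)oct-5-enoic acid F11. Esterification with 22 (DCC, DMAP, 0 °C) gives (1R)-1-[(3R)-5-oxotetrahydrofuran-3-yl]but-3-en-1-yl (E)-6-methyl-2-methylene-8-(2,6,6-trimethylcyclohex-1-en-1-yl)oct-5-enoate F12. Ring-closing metathesis with the second-generation Grubbs catalyst then gives 28.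

**Further compounds**
F1 | step 2 | 2,4,4-trimethylcyclohex-2-en-1-one | CC1=CC(C)(C)CCC1=O
F2 | step 2 | 1,5,5-trimethyl-7-oxabicyclo[4.1.0]heptan-2-one | CC12OC1C(C)(C)CCC2=O
F3 | step 2 | 2,6,6-trimethylcyclohex-2-en-1-ol | CC1=CCCC(C)(C)C1O
F4 | step 2 | 2,6,6-trimethylcyclohex-2-en-1-one | CC1=CCCC(C)(C)C1=O
F5 | step 11 | 3-(dimethoxymethyl)furan | COC(OC)c1ccoc1
F6 | step 11 | 4-(dimethoxymethyl)furan-2(5H)-one | COC(OC)C1=CC(=O)OC1
F7 | step 11 | (R)-4-(dimethoxymethyl)dihydrofuran-2(3H)-one | COC(OC)[C@H]1COC(=O)C1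
F8 | step 11 | (R)-5-oxotetrahydrofuran-3-carbaldehyde | O=C[C@H]1COC(=O)C1
F9 | step 15 | ethyl (E)-2-(diethoxyphosphoryl)-6-methyl-8-(2,6,6-trimethylcyclohex-1-en-1-yl)oct-5-enoate | CCOC(=O)C(CC/C=C(\C)CCC1=C(C)CCCC1(C)C)P(=O)(OCC)OCC
F10 | step 15 | ethyl (E)-6-methyl-2-methylene-8-(2,6,6-trimethylcyclohex-1-en-1-yl)oct-5-enoate | CCOC(=O)C(=C)CC/C=C(\C)CCC1=C(C)CCCC1(C)C
F11 | step 15 | (E)-6-methyl-2-methylene-8-(2,6,6-trimethylcyclohex-1-en-1-yl)oct-5-enoic acid | OC(=O)C(=C)CC/C=C(\C)CCC1=C(C)CCCC1(C)C
F12 | step 15 | (1R)-1-[(3R)-5-oxotetrahydrofuran-3-yl]but-3-en-1-yl (E)-6-methyl-2-methylene-8-(2,6,6-trimethylcyclohex-1-en-1-yl)oct-5-enoate | O=C(O[C@H](CC=C)[C@H]1COC(=O)C1)C(=C)CC/C=C(\C)CCC1=C(C)CCCC1(C)C
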